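**Plan**

1. Target atoms are numbered as in 3,3a-dihydro-1-benzofuran-4,6(2H,5H)-dione (O1, C2, C3, C3a, C4, C5, C6, C7, C7a). Retrosynthesis: the ether bond O1–C2 is first traded for a bond from the tertiary carbinol oxygen to C7a (isomeric dihydropyran); then C3–C3a is cut (ring-carbon nucleophile plus primary tosylate); then the tertiary C–O bond (prenylated acylfilicinic acid plus a C10 epoxy tosylate); last the prenyl, methyl and acyl bonds back to phloroglucinol.
2. Forward: the carbocycle is the phloroglucinol ring (C-acylation, gem-dimethylation at C5, prenylation at C3a). The C10 chain is hung on the C7a oxygen through its tertiary carbon, a temporary dihydropyran is closed by the C3–C3a bond, and acid then contracts it to the dihydrofuran.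
3. Enabling feature: C3a lies between the enol-ether carbon C7a and the C4 ketone and is vinylogous, through C7a=C7, to the C6/acyl β-diketone, so one mild deprotonation makes it a soft carbon nucleophile. C4 is flanked by the quaternary carbons C3a and C5 and can never carry an enol ether, so a side-chain oxygen can only sit on C7a and the pyran-to-furan switch has a single outcome.
4. Stereochemistry: the sec-butyl centre is bought ((R)-2-methylbutanoic acid). C2 and the carbinol carbon come from Sharpless epoxidation of geraniol with D-(−)-diethyl tartrate (the tertiary carbon is inverted once when the ether is made, C2 is never touched). C3a is set in the key step by a chair transition state of the closing dihydropyran.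

Key step: step 7

Assumption: dienone 6 reacts as its usual tautomer, with the free enol OH on C-5 (next to the gem-dimethyl carbon) and the chelated enol OH on C-3 (next to the acyl group).

**Route**

Step 1
Reactants: 1 phloroglucinol; 2 (R)-2-methylbutanoic acid
Product: 4 (2R)-2-methyl-1-(2,4,6-trihydroxyphenyl)butan-1-one, via acid chloride 3 (not isolated)
Conditions: (COCl)2, cat. DMF, CH2Cl2, 0 °C to rt; then 1, AlCl3, PhNO2, rt to 40 °C
Reagents that add atoms: none
Why: Friedel–Crafts C-acylation of the threefold-symmetric, electron-rich arene can give only one regioisomer, and the α-stereocentre of 2 should be carried through because neither stage uses base.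

Step 2
Reactants: 4 acylphloroglucinol
Product: 5 3,5-dihydroxy-4,4-dimethyl-2-[(2R)-2-methylbutanoyl]cyclohexa-2,5-dien-1-one
Conditions: MeI (2.2 equiv), NaOMe, MeOH, 0 °C to rt
Reagents that add atoms: iodomethane CI
Why: dearomatising double C-methylation of the phloroglucinol polyanion at one ring carbon is the known entry to acylfilicinic acids; no stereocentre is formed.

Step 3
Reactants: 5 acylfilicinic acid
Product: 6 3,5-dihydroxy-4,4-dimethyl-2-[(2R)-2-methylbutanoyl]-6-(3-methylbut-2-en-1-yl)cyclohexa-2,5-dien-1-one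
Conditions: prenyl bromide (1.0 equiv), NaOMe, MeOH, 0 °C
Reagents that add atoms: prenyl bromide (1-bromo-3-methylbut-2-ene) CC(C)=CCBr
Why: C-allylation of the vinylogous acid anion at the only remaining ring CH (soft allylic halide in a protic solvent favours carbon over oxygen); no stereocentre is formed.

Step 4
Reactants: 7 geraniol
Product: 8 (2R,3R)-2,3-epoxygeraniol, [(2R,3R)-3-methyl-3-(4-methylpent-3-en-1-yl)oxiran-2-yl]methanol
Conditions: Ti(OiPr)4 (cat.), D-(−)-diethyl tartrate (cat.), t-BuOOH, 4 Å molecular sieves, CH2Cl2, −20 °C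
Reagents that add atoms: tert-butyl hydroperoxide CC(C)(C)OO
Why: Sharpless asymmetric epoxidation; the D-tartrate ligand directs oxygen to the face of the allylic alcohol that gives the (2R,3R)-epoxide, so both side-chain stereocentres are set together.

Step 5
Reactants: 8 epoxy alcohol
Product: 9 [(2R,3R)-3-methyl-3-(4-methylpent-3-en-1-yl)oxiran-2-yl]methyl 4-methylbenzenesulfonate
Conditions: TsCl, Et3N, cat. DMAP, CH2Cl2, 0 °C
Reagents that add atoms: p-toluenesulfonyl chloride Cc1ccc(cc1)S(Cl)(=O)=O
Why: sulfonylation of the primary alcohol; no bond to a stereocentre is touched.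

Step 6
Reactants: 6 prenylated acylfilicinic acid; 9 epoxy tosylate
Product: 11 (2R,3S)-3-{[5-hydroxy-4,4-dimethyl-6-[(2R)-2-methylbutanoyl]-2-(3-methylbut-2-en-1-yl)-3-oxocyclohexa-1,5-dien-1-yl]oxy}-3,7-dimethyl-2-(triethylsilyloxy)oct-6-en-1-yl 4-methylbenzenesulfonate, via silyl enol ether 10 (not isolated)
Conditions: 6, Et3SiOTf (1.2 equiv), 2,6-di-tert-butyl-4-methylpyridine (1.1 equiv), CH2Cl2, −78 °C; then 9, −78 to −20 °C; aq. NaHCO3
Reagents that add atoms: triethylsilyl trifluoromethanesulfonate CC[Si](CC)(CC)OS(=O)(=O)C(F)(F)F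
Why: Proposed new method: silylation of the free enol OH gives the vinylogous silyl ester 10, whose distal carbonyl oxygen (on C-1) is the only site left for a silyl-activated epoxide because the α-carbon is fully substituted; it should open 9 at the tertiary carbon with inversion (borderline SN2 on the silyloxonium ion, giving the 3S centre) while Et3Si passes from the enol oxygen to the epoxide oxygen and carries the chain; the closest known reaction types are the Lewis-acid-catalysed opening of epoxides by silylated heteroatom nucleophiles with O-silyl transfer and the C-3-selective opening of 2,3-epoxy alcohol derivatives by carboxylic acids.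

Step 7
Reactants: 11 tertiary enol ether tosylate
Product: 12 (2S,3R,4aS)-2,6,6-trimethyl-8-[(2R)-2-methylbutanoyl]-4a-(3-methylbut-2-en-1-yl)-2-(4-methylpent-3-en-1-yl)-3-(triethylsilyloxy)-3,4-dihydro-2H-chromene-5,7(4aH,6H)-dione
Conditions: Cs2CO3 (1.5 equiv), MeCN (0.01 M), 60 °C
Reagents that add atoms: none
Why: Cs2CO3 removes the chelated enol proton of 11, and the charge of the resulting vinylogous β-triketone enolate is shared by the prenyl-bearing ring carbon, which displaces the primary tosylate in an intramolecular SN2 alkylation. The closest known reaction type is the C-alkylation of dearomatised acylphloroglucinol (2-substituted cyclic 1,3-dicarbonyl) anions that builds their quaternary carbons, run here within one molecule. The dihydropyran closes in the 6-(enolendo)-exo-tet mode, in which the in-plane ether oxygen and the three-atom chain can place the CH2 carbon above the enolate carbon without strain. The new quaternary centre (C-4a of 12, C3a of the target) is set by a chair-like transition state in which the silyloxy group on C-3 and the 4-methylpentenyl chain on C-2 are equatorial and the prenyl group becomes axial, so carbon is delivered to the face that gives the 4aS configuration. The step needs C- over O-alkylation and attack at the prenyl-bearing rather than the acyl-bearing carbon: O-alkylation would need an eight-membered ring, and the acyl-bearing carbon is more hindered, is held in the metal chelate and would lose the conjugated enol ether on alkylation.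

Step 8
Reactants: 12 silylated pyran
Product: 14 (2R,3aS)-2-[(2S)-2-hydroxy-6-methylhept-5-en-2-yl]-5,5-dimethyl-7-[(2R)-2-methylbutanoyl]-3a-(3-methylbut-2-en-1-yl)-3,3a-dihydro-1-benzofuran-4,6(2H,5H)-dione (target), via hydroxy pyran 13 (not isolated)
Conditions: TsOH·H2O (0.2 equiv), THF–H2O (10:1), 40 °C
Reagents that add atoms: none
Why: acid cleaves the silyl ether to 13, and the freed secondary hydroxyl should then replace the tertiary alkoxy group on the enol-ether carbon by addition–elimination (vinylogous transesterification, directly or through the hydrolysed triketone), contracting the dihydropyran to the dihydrofuran; no bond to a stereocentre is broken, and the C4 ketone between two quaternary carbons cannot take part, so only one furan isomer can form.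

**Compound list**

1 | phloroglucinol (benzene-1,3,5-triol) | Oc1cc(O)cc(O)c1 | starting material
2 | (R)-2-methylbutanoic acid | CC[C@@H](C)C(=O)O | starting material
3 | (R)-2-methylbutanoyl chloride | CC[C@@H](C)C(=O)Cl | intermediate
4 | (2R)-2-methyl-1-(2,4,6-trihydroxyphenyl)butan-1-one | CC[C@@H](C)C(=O)c1c(O)cc(O)cc1O | intermediate
5 | 3,5-dihydroxy-4,4-dimethyl-2-[(2R)-2-methylbutanoyl]cyclohexa-2,5-dien-1-one | CC[C@@H](C)C(=O)C1=C(O)C(C)(C)C(O)=CC1=O | intermediate
6 | 3,5-dihydroxy-4,4-dimethyl-2-[(2R)-2-methylbutanoyl]-6-(3-methylbut-2-en-1-yl)cyclohexa-2,5-dien-1-one | CC[C@@H](C)C(=O)C1=C(O)C(C)(C)C(O)=C(CC=C(C)C)C1=O | intermediate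
7 | geraniol, (2E)-3,7-dimethylocta-2,6-dien-1-ol | CC(C)=CCC/C(C)=C/CO | starting material
8 | (2R,3R)-2,3-epoxygeraniol | OC[C@H]1O[C@]1(C)CCC=C(C)C | intermediate
9 | [(2R,3R)-3-methyl-3-(4-methylpent-3-en-1-yl)oxiran-2-yl]methyl 4-methylbenzenesulfonate | Cc1ccc(cc1)S(=O)(=O)OC[C@H]1O[C@]1(C)CCC=C(C)C | intermediate
10 | 3-hydroxy-4,4-dimethyl-2-[(2R)-2-methylbutanoyl]-6-(3-methylbut-2-en-1-yl)-5-(triethylsilyloxy)cyclohexa-2,5-dien-1-one | CC[C@@H](C)C(=O)C1=C(O)C(C)(C)C(O[Si](CC)(CC)CC)=C(CC=C(C)C)C1=O | intermediate
11 | (2R,3S)-3-{[5-hydroxy-4,4-dimethyl-6-[(2R)-2-methylbutanoyl]-2-(3-methylbut-2-en-1-yl)-3-oxocyclohexa-1,5-dien-1-yl]oxy}-3,7-dimethyl-2-(triethylsilyloxy)oct-6-en-1-yl 4-methylbenzenesulfonate | CC[C@@H](C)C(=O)C1=C(O)C(C)(C)C(=O)C(CC=C(C)C)=C1O[C@@](C)(CCC=C(C)C)[C@H](O[Si](CC)(CC)CC)COS(=O)(=O)c1ccc(C)cc1 | intermediate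
12 | (2S,3R,4aS)-2,6,6-trimethyl-8-[(2R)-2-methylbutanoyl]-4a-(3-methylbut-2-en-1-yl)-2-(4-methylpent-3-en-1-yl)-3-(triethylsilyloxy)-3,4-dihydro-2H-chromene-5,7(4aH,6H)-dione | CC[C@@H](C)C(=O)C1=C2O[C@@](C)(CCC=C(C)C)[C@H](O[Si](CC)(CC)CC)C[C@]2(CC=C(C)C)C(=O)C(C)(C)C1=O | intermediate
13 | (2S,3R,4aS)-3-hydroxy-2,6,6-trimethyl-8-[(2R)-2-methylbutanoyl]-4a-(3-methylbut-2-en-1-yl)-2-(4-methylpent-3-en-1-yl)-3,4-dihydro-2H-chromene-5,7(4aH,6H)-dione | CC[C@@H](C)C(=O)C1=C2O[C@@](C)(CCC=C(C)C)[C@H](O)C[C@]2(CC=C(C)C)C(=O)C(C)(C)C1=O | intermediate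
14 | (2R,3aS)-2-[(2S)-2-hydroxy-6-methylhept-5-en-2-yl]-5,5-dimethyl-7-[(2R)-2-methylbutanoyl]-3a-(3-methylbut-2-en-1-yl)-3,3a-dihydro-1-benzofuran-4,6(2H,5H)-dione (CNP0306408.2) | CC[C@@H](C)C(=O)C1=C2O[C@@H]([C@@](C)(O)CCC=C(C)C)C[C@]2(CC=C(C)C)C(=O)C(C)(C)C1=O | target

**Step count**

Total: 8 steps. Longest linear sequence: 6 steps (steps 1, 2, 3, 6, 7 and 8, from phloroglucinol).

**Steps most likely to fail**

Step 6 (proposed new method). Silylation or alkylation may take place on the wrong ring oxygen. The hindered oxygen next to the acyl group may react too slowly, so that the activated epoxide rearranges or eliminates instead. Opening through a free tertiary cation would erode the configuration at the tertiary carbon. Fallback with known chemistry, setting out from 6 and 8 and coming back at 11: the free epoxy alcohol 8 is opened at C-3 by the vinylogous acid 6 in the presence of Ti(OiPr)4 (the established C-3-selective opening of 2,3-epoxy alcohols by carboxylic acids and phenols, with inversion) to give the diol ether F1. Its primary hydroxyl is tosylated selectively (TsCl, Et3N, cat. Bu2SnO) to give the hydroxy tosylate F2. Silylation of the secondary hydroxyl (Et3SiOTf, 2,6-lutidine) then gives 11.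

Step 7. The enolate may eliminate the tosylate instead of displacing it, may be alkylated at the acyl-bearing carbon, or may close through a boat-like transition state with poor facial selectivity. Fallback, setting out from 6 and 9 and coming back at 13: the carbon–carbon bond is made between the two molecules first, by C-alkylation of the anion of 6 with 9 at the prenyl-bearing carbon (Cs2CO3, DMF), which gives the C-alkylated epoxide F3 as both configurations at the new quaternary carbon. Catalytic camphorsulfonic acid in CH2Cl2 then lets the enol oxygen open the epoxide at the tertiary carbon in the 6-endo mode with inversion. This gives 13 together with its 4a-epimer F4, which is removed by chromatography; 13 is then treated as in step 8.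

Step 8. The ring switch may stop at an equilibrium mixture or stay on the pyran side, and prolonged acid may ionise the tertiary ether carbon. Fallback, setting out from 12 and coming back at 14: the tertiary enol ether is cleaved irreversibly by hydroxide (LiOH, THF–H2O; addition–elimination at the enol-ether carbon, the tertiary C–O bond stays intact) to give the ring-opened silyloxy triketone F5. HF·pyridine in MeCN then removes the silyl group, and the resulting dihydroxy triketone F6 closes under the same acidic conditions through its secondary hydroxyl (kinetic preference over the tertiary one) to give 14.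

Further compounds
F1 | step 6 | (2R,3S)-3-{[5-hydroxy-4,4-dimethyl-6-[(2R)-2-methylbutanoyl]-2-(3-methylbut-2-en-1-yl)-3-oxocyclohexa-1,5-dien-1-yl]oxy}-3,7-dimethyloct-6-ene-1,2-diol | CC[C@@H](C)C(=O)C1=C(O)C(C)(C)C(=O)C(CC=C(C)C)=C1O[C@@](C)(CCC=C(C)C)[C@H](O)CO
F2 | step 6 | (2R,3S)-2-hydroxy-3-{[5-hydroxy-4,4-dimethyl-6-[(2R)-2-methylbutanoyl]-2-(3-methylbut-2-en-1-yl)-3-oxocyclohexa-1,5-dien-1-yl]oxy}-3,7-dimethyloct-6-en-1-yl 4-methylbenzenesulfonate | CC[C@@H](C)C(=O)C1=C(O)C(C)(C)C(=O)C(CC=C(C)C)=C1O[C@@](C)(CCC=C(C)C)[C@H](O)COS(=O)(=O)c1ccc(C)cc1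
F3 | step 7 | 3-hydroxy-4,4-dimethyl-2-[(2R)-2-methylbutanoyl]-6-{[(2R,3R)-3-methyl-3-(4-methylpent-3-en-1-yl)oxiran-2-yl]methyl}-6-(3-methylbut-2-en-1-yl)cyclohex-2-ene-1,5-dione, both configurations at C-6 | CC[C@@H](C)C(=O)C1=C(O)C(C)(C)C(=O)C(CC=C(C)C)(C[C@H]2O[C@]2(C)CCC=C(C)C)C1=O
F4 | step 7 | (2S,3R,4aR)-3-hydroxy-2,6,6-trimethyl-8-[(2R)-2-methylbutanoyl]-4a-(3-methylbut-2-en-1-yl)-2-(4-methylpent-3-en-1-yl)-3,4-dihydro-2H-chromene-5,7(4aH,6H)-dione | CC[C@@H](C)C(=O)C1=C2O[C@@](C)(CCC=C(C)C)[C@H](O)C[C@@]2(CC=C(C)C)C(=O)C(C)(C)C1=O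
F5 | step 8 | (4S)-3-hydroxy-4-[(2R,3S)-3-hydroxy-3,7-dimethyl-2-(triethylsilyloxy)oct-6-en-1-yl]-6,6-dimethyl-2-[(2R)-2-methylbutanoyl]-4-(3-methylbut-2-en-1-yl)cyclohex-2-ene-1,5-dione | CC[C@@H](C)C(=O)C1=C(O)[C@](CC=C(C)C)(C[C@@H](O[Si](CC)(CC)CC)[C@@](C)(O)CCC=C(C)C)C(=O)C(C)(C)C1=O
F6 | step 8 | (4S)-4-[(2R,3S)-2,3-dihydroxy-3,7-dimethyloct-6-en-1-yl]-3-hydroxy-6,6-dimethyl-2-[(2R)-2-methylbutanoyl]-4-(3-methylbut-2-en-1-yl)cyclohex-2-ene-1,5-dione | CC[C@@H](C)C(=O)C1=C(O)[C@](CC=C(C)C)(C[C@@H](O)[C@@](C)(O)CCC=C(C)C)C(=O)C(C)(C)C1=O
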